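- If you take over blue and amber, carry one number, the live initiator x: the initiator loading less the stray impurity, each as a fraction of the free monomer charged, which I made 1.90 % in blue and 11.9 % in amber. I treated the stray impurity as the limiting reagent of that pair.

in all of them: free monomer 0.10 M; stray impurity 3.1 mM
- dusk: protic impurity 0.010 M; initiator 3.8 mol%; run made earlier
- summer: protic impurity 0.010 M; initiator 9.1 mol%; run made earlier
- winter: protic impurity 0.010 M; initiator 18 mol%; run made earlier
- blue: protic impurity 0.0100 M; initiator 5 mol%; time 50 min
- amber: protic impurity 0.0100 M; initiator 15 mol%; time 50 min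

| run | time / min | monomer in chains / % | free monomer / % |
|---|---|---|---|
| dusk | 4.00 | 9.8 | 79.0 |
| dusk | 12.0 | 9.6 | 78.4 |
| dusk | 25.0 | 9.4 | 78.1 |
| dusk | 40.0 | 10.9 | 81.1 |
| dusk | 50.0 | 10.1 | 78.6 |
| summer | 4.00 | 49.5 | 40.9 |
| summer | 12.0 | 51.3 | 39.6 |
| summer | 25.0 | 51.4 | 40.5 |
| summer | 40.0 | 50.6 | 38.6 |
| summer | 50.0 | 50.9 | 37.9 |
| winter | 4.00 | 73.6 | 15.0 |
| winter | 8.00 | 73.7 | 15.3 |
| winter | 15.0 | 73.1 | 15.4 |
| winter | 25.0 | 75.5 | 15.2 |
| winter | 50.0 | 76.5 | 15.8 |

(scatter of a reading: 1 percentage point)

- the average divides the monomer in chains by the number of chains begun, living and dead together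
- steps thought possible: free monomer + initiator -> living end + monomer in chains; free monomer + living end -> monomer in chains + living end; monomer in chains + living end -> free monomer + living end; initiator + stray impurity -> spent initiator A; protic impurity + free monomer -> quenched substrate; living end -> dead end B
- the earlier runs do not show the number of chains; that part of a forecast is a guess

1. which of the two ends with the longer chains by the average number of monomer units in a chain (chains begun, living or dead) ("neither" if they lie within 10 %) (blue / amber / neither)
2. average number of monomer units in a chain (chains begun, living or dead) at the end, blue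
3. average number of monomer units in a chain (chains begun, living or dead) at the end, amber

- Winter sat still within the scatter: its free monomer read 15.0 % at 4.00 min and 15.8 % at 50.0 min, so I told you not to wait for more.
- The protic impurity takes 10.0 % of the free monomer, and summer's free monomer plus monomer in chains averaged 90.2 %, so I left w = 90.0 % to share.
- With λ = ln(w/free monomer), the mean readings gave 0.130 at x = 0.700 % in dusk, 0.824 at 6.00 % in summer and 1.77 at 14.9 % in winter; I stepped λ straight between neighbouring runs.
- So I expected 67.6 % free monomer and 22.4 % in chains in blue, and 21.1 % and 68.9 % in amber.
- The earlier runs count no chains, so I guessed one chain per unit of x: 11.8 units in blue, 5.79 in amber, about twice.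
- I asked that the stray impurity charge stay untouched, because in blue it is more than x: 3.10 % against 1.90 %.
- The forecast named blue, at 11.6 units against 5.8, slightly below my blue figure, with the words “The living ends are dying quickly”.
- Blue gave 11.6 units and amber 5.87, with 22.0 % and 69.9 % in chains, so blue ended longer.

    free monomer + initiator → living end + monomer in chains (k = 1.80 L mol⁻¹ s⁻¹)
    free monomer + living end → monomer in chains + living end, rate k2*[living end]*[free monomer] (k = 3.40 L mol⁻¹ s⁻¹)
    monomer in chains + living end → free monomer + living end, rate k3*[living end] as long as [monomer in chains] is above zero (k = 0.0340 s⁻¹)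
    initiator + stray impurity → spent initiator A (k = 690 L mol⁻¹ s⁻¹)
    protic impurity + free monomer → quenched substrate (k = 1.60 L mol⁻¹ s⁻¹)
    living end → dead end B (k = 0.0220 s⁻¹)

- Amber's neighbour was charged with 0.012 M of stray impurity, so I took the extra 8.90 % off amber's x and kept 3.00 %. Stepping λ between dusk and summer put free monomer at 58.5 % and monomer in chains at 31.5 %, which made 10.5 units. That flask held 58.1 % free monomer, 31.9 % in chains and dead end B at 3.00 % of the monomer charge, and its chains averaged 10.6 units.

(Readings and results were generated by integration with constants of no real substance; the scatter is artificial.)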